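**Plan**
1. The 14-membered lactone ring (O13, C1–C13) is cut at C9–C10. C10 is a ring CH2 between alkenyl carbon C9 and carbinol carbon C11, so this bond joins two electrophiles, an E-alkenyl bromide at C9 and a terminal epoxide C10–C11, by nickel-catalysed reductive coupling that also frees the C11 hydroxyl.
2. Further cuts: the O13–C1 ester, C3–C4 and C6–C7 (two allyl–alkenyl Stille couplings), C12–C13 and C14–C15 (two allylborations). The acid of the arm on C3 is carried as a silylated primary alcohol.
3. Forward: decanal gives the C10–C24 epoxy alcohol, but-2-yn-1-ol gives the C4–C9 dibromodiene, and a silyloxybutyne gives the C1–C3 stannyl enoic acid. These are joined by esterification at O13 and Stille coupling at C3–C4, then the only ring is closed at C9–C10.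
4. Desilylation and oxidation of the arm alcohol to the acid finish the synthesis.
5. Stereochemistry: C15 and C13 come from two reagent-controlled Brown allylborations, C11 from a 1,3-syn iodocarbonate cyclisation relayed from C13. The E geometries at C2=C3, C5=C6 and C8=C9 come from thermodynamic stannylcupration, an E-alkenylstannane and syn hydrozirconation, each carried through the couplings with retention.

Key step: step 17

Remark on numbering: C1 is the lactone carbonyl, C13 the carbon bearing the ring oxygen, C14–C24 the side chain, C1'–C2' the arm on C3.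
Remark on supply: (E)-3-(tributylstannyl)prop-2-en-1-ol, 4-(tert-butyldimethylsilyloxy)but-1-yne and both enantiomeric B-allyldiisopinocampheylboranes are taken as catalogue reagents.

**Route**

Step 1
Reactants: 1 decanal
Product: 3 (S)-tridec-1-en-4-ol, via borinate ester 2 (not isolated)
Conditions: lIpc2B(allyl) [(−)-Ipc2B(allyl), (−)-α-pinene series], Et2O, −78 °C; then NaOH, H2O2, 0 °C → rt
Reagents that add atoms: lIpc2B(allyl), B-allylbis[(1S,2R,3S,5S)-isopinocampheyl]borane, C=CCB([C@H]1C[C@H]2C[C@@H]([C@@H]1C)C2(C)C)[C@H]1C[C@H]2C[C@@H]([C@@H]1C)C2(C)C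
Why: Brown allylboration through a chair six-membered transition state in which the (−)-α-pinene-derived ligands direct the allyl group to the Re face of the aldehyde, which should set C15 as S.

Step 2
Reactants: 3 (S)-tridec-1-en-4-ol
Product: 4 (S)-tert-butyldimethyl(tridec-1-en-4-yloxy)silane
Conditions: TBSCl, imidazole, DMF, rt
Reagents that add atoms: tert-butyldimethylsilyl chloride, CC(C)(C)[Si](C)(C)Cl
Why: Standard silylation of a secondary alcohol; this ether masks O15 until the penultimate step.

Step 3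
Reactants: 4 (S)-tert-butyldimethyl(tridec-1-en-4-yloxy)silane
Product: 6 (S)-3-(tert-butyldimethylsilyloxy)dodecanal, via ozonide 5 (not isolated)
Conditions: O3, CH2Cl2, −78 °C; PPh3, −78 °C → rt
Reagents that add atoms: ozone, [O-][O+]=O
Why: Ozonolysis with reductive work-up cleaves the only alkene to the C13 aldehyde without touching the β-silyloxy stereocentre.

Step 4
Reactants: 6 (S)-3-(tert-butyldimethylsilyloxy)dodecanal
Product: 8 (4S,6S)-6-(tert-butyldimethylsilyloxy)pentadec-1-en-4-ol, via borinate ester 7 (not isolated)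
Conditions: dIpc2B(allyl) [(+)-Ipc2B(allyl), (+)-α-pinene series], Et2O, −78 °C; then NaOH, H2O2, 0 °C → rt
Reagents that add atoms: dIpc2B(allyl), B-allylbis[(1R,2S,3R,5R)-isopinocampheyl]borane, C=CCB([C@@H]1C[C@@H]2C[C@H]([C@H]1C)C2(C)C)[C@@H]1C[C@@H]2C[C@H]([C@H]1C)C2(C)C
Why: Second Brown allylboration under reagent control: the (+)-α-pinene-derived reagent adds to the Si face and should set C13 as S, anti to the C15 silyl ether, overriding the weak bias of the β-silyloxy group.

Step 5
Reactants: 8 (4S,6S)-6-(tert-butyldimethylsilyloxy)pentadec-1-en-4-ol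
Product: 9 tert-butyl (4S,6S)-6-(tert-butyldimethylsilyloxy)pentadec-1-en-4-yl carbonate
Conditions: Boc2O, DMAP (cat.), MeCN, rt
Reagents that add atoms: di-tert-butyl dicarbonate, CC(C)(C)OC(=O)OC(=O)OC(C)(C)C
Why: DMAP-catalysed acylation of the homoallylic alcohol installs the carbonate that serves as internal oxygen nucleophile in the next step.

Step 6
Reactants: 9 tert-butyl (4S,6S)-6-(tert-butyldimethylsilyloxy)pentadec-1-en-4-yl carbonate
Product: 10 (4R,6S)-4-(iodomethyl)-6-[(S)-2-(tert-butyldimethylsilyloxy)undecyl]-1,3-dioxan-2-one (4,6-cis)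
Conditions: IBr, PhMe, −85 °C
Reagents that add atoms: iodine monobromide, IBr
Why: Iodocarbonate cyclisation (iodonium-induced 6-exo attack of the carbonate carbonyl, loss of the tert-butyl cation) through a chair transition state with both substituents equatorial, which should set C11 syn to C13.

Step 7
Reactants: 10 (4R,6S)-4-(iodomethyl)-6-[(S)-2-(tert-butyldimethylsilyloxy)undecyl]-1,3-dioxan-2-one
Product: 11 (2S,4S)-4-(tert-butyldimethylsilyloxy)-1-[(R)-oxiran-2-yl]tridecan-2-ol
Conditions: K2CO3, MeOH, 0 °C → rt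
Reagents that add atoms: none
Why: Methanolysis of the cyclic carbonate frees the C11 alkoxide, which displaces the primary iodide (3-exo-tet) with the C11–O bond untouched, giving the syn epoxy alcohol with O13 free.

Step 8
Reactants: 12 but-2-yn-1-ol
Product: 14 (E)-3-bromobut-2-en-1-ol, via alkenylzirconocene 13 (not isolated)
Conditions: Cp2Zr(H)Cl (2.3 equiv), THF, 0 °C → rt; NBS, 0 °C; dil. HCl work-up
Reagents that add atoms: N-bromosuccinimide, O=C1CCC(=O)N1Br
Why: Hydrozirconation of a 2-alkyne is a syn addition that places zirconium on the methyl-bearing carbon, and bromodezirconation with retention gives the E-alkenyl bromide that becomes C8=C9–Br.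

Step 9
Reactants: 14 (E)-3-bromobut-2-en-1-ol
Product: 15 (E)-1,3-dibromobut-2-ene
Conditions: PBr3 (0.4 equiv), Et2O, 0 °C
Reagents that add atoms: phosphorus tribromide, BrP(Br)Br
Why: Bromination of a primary allylic alcohol with PBr3 leaves the alkenyl bromide and the alkene geometry untouched.

Step 10
Reactants: 15 (E)-1,3-dibromobut-2-ene; 16 (E)-3-(tributylstannyl)prop-2-en-1-ol
Product: 17 (2E,5E)-6-bromohepta-2,5-dien-1-ol
Conditions: Pd2(dba)3 (2.5 mol %), AsPh3 (10 mol %), THF, 40 °C
Reagents that add atoms: none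
Why: Stille coupling of an alkenylstannane with an allylic bromide: zerovalent palladium ionises only the allylic C–Br bond and the alkenyl group is delivered to the unsubstituted CH2 terminus, forming C6–C7 with both alkene geometries kept.

Step 11
Reactants: 17 (2E,5E)-6-bromohepta-2,5-dien-1-ol
Product: 18 (2E,5E)-1,6-dibromohepta-2,5-diene
Conditions: CBr4, PPh3, CH2Cl2, 0 °C
Reagents that add atoms: carbon tetrabromide, BrC(Br)(Br)Br
Why: Appel bromination of the primary allylic alcohol under neutral conditions, which the skipped diene tolerates.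

Step 12
Reactants: 19 tert-butyl(but-3-yn-1-yloxy)dimethylsilane
Product: 21 methyl 5-(tert-butyldimethylsilyloxy)pent-2-ynoate, via lithium acetylide 20 (not isolated)
Conditions: n-BuLi, THF, −78 °C; ClCO2Me, −78 → 0 °C
Reagents that add atoms: methyl chloroformate, COC(=O)Cl
Why: Deprotonation of the terminal alkyne and C-acylation of the acetylide introduces C1.

Step 13
Reactants: 21 methyl 5-(tert-butyldimethylsilyloxy)pent-2-ynoate
Product: 23 methyl (Z)-5-(tert-butyldimethylsilyloxy)-3-(trimethylstannyl)pent-2-enoate, via alkenylcuprate 22 (not isolated)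
Conditions: Me3SnSnMe3, MeLi, THF, −20 °C; CuSPh, −20 °C; then 21, −78 → −48 °C, 4 h; aq NH4Cl (pH 8), MeOH
Reagents that add atoms: hexamethylditin (source of Me3Sn by way of Me3SnLi and Li[Me3SnCu(SPh)]), C[Sn](C)(C)[Sn](C)(C)C
Why: Stannylcupration of a 2-alkynoate: at −48 °C the first-formed adduct equilibrates to the cuprate with tin cis to the ester, and protonation should give the Z-stannyl enoate, which fixes the C2=C3 geometry.

Step 14
Reactants: 23 methyl (Z)-5-(tert-butyldimethylsilyloxy)-3-(trimethylstannyl)pent-2-enoate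
Product: 24 (Z)-5-(tert-butyldimethylsilyloxy)-3-(trimethylstannyl)pent-2-enoic acid
Conditions: LiOH·H2O, THF/MeOH/H2O, rt; then dil. HCl to pH 4–5, 0 °C
Reagents that add atoms: lithium hydroxide (oxygen of the carboxyl OH), [Li+].[OH-]
Why: Saponification of the methyl ester; the alkenylstannane is stable to hydroxide and the mildly acidic work-up avoids protodestannylation.

Step 15
Reactants: 24 (Z)-5-(tert-butyldimethylsilyloxy)-3-(trimethylstannyl)pent-2-enoic acid; 11 (2S,4S)-4-(tert-butyldimethylsilyloxy)-1-[(R)-oxiran-2-yl]tridecan-2-ol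
Product: 26 (2S,4S)-4-(tert-butyldimethylsilyloxy)-1-[(R)-oxiran-2-yl]tridecan-2-yl (Z)-5-(tert-butyldimethylsilyloxy)-3-(trimethylstannyl)pent-2-enoate, via O-acylisourea 25 (not isolated)
Conditions: DCC, DMAP (0.3 equiv), CH2Cl2, 0 °C → rt
Reagents that add atoms: none
Why: Steglich esterification at O13; the carbinol stereocentre is not involved, and the acid carries no doubly allylic CH2 at this stage, so the skipped triene is never exposed to carboxyl activation.

Step 16
Reactants: 26 the stannyl enoate ester of epoxy alcohol 11; 18 (2E,5E)-1,6-dibromohepta-2,5-diene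
Product: 27 (2S,4S)-4-(tert-butyldimethylsilyloxy)-1-[(R)-oxiran-2-yl]tridecan-2-yl (2E,5E,8E)-9-bromo-3-[2-(tert-butyldimethylsilyloxy)ethyl]deca-2,5,8-trienoate
Conditions: Pd2(dba)3·CHCl3 (5 mol %), AsPh3 (20 mol %), NMP, rt → 40 °C; 18 (1.5 equiv)
Reagents that add atoms: none
Why: Stille coupling of the Z-alkenylstannane with the allylic bromide forms C3–C4 at the CH2 terminus with retention at both partners; alkyl epoxides and the trisubstituted alkenyl bromide should be inert to zerovalent palladium under these mild conditions.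

Step 17
Reactants: 27 the C13 ester carrying the C9 alkenyl bromide and the C10–C11 epoxide
Product: 29 (3E,6E,9E,12S,14S)-12-hydroxy-10-methyl-4-[2-(tert-butyldimethylsilyloxy)ethyl]-14-[(S)-2-(tert-butyldimethylsilyloxy)undecyl]oxacyclotetradeca-3,6,9-trien-2-one, via iodohydrin 28 (not isolated)
Conditions: NiI2 (30 mol %), 4,4'-di-tert-butyl-2,2'-bipyridine (30 mol %), NaI (0.5 equiv), Et3N·HCl (1.5 equiv), Zn powder (4 equiv), DMA, 30 °C; 27 added by syringe pump over 16 h, final 1 mM
Reagents that add atoms: none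
Why: Proposed new method: iodide opens the ammonium-activated terminal epoxide at the CH2 carbon C10 to iodohydrin 28, zerovalent nickel inserts into the C9–Br bond, halogen abstraction by a low-valent nickel species gives the C10 radical, this radical is trapped by the alkenyl complex of divalent nickel in the same molecule, and C(sp2)–C(sp3) reductive elimination from trivalent nickel forms C9–C10 while zinc turns the catalyst over. The closest known reaction type is the intermolecular nickel/bipyridine reductive coupling of aryl and vinyl halides with terminal epoxides under iodide co-catalysis, and of alkenyl bromides with primary alkyl iodides; what is new is its use as a ring closure. The 14-membered ring closes by macrocyclic radical capture and reductive elimination at nickel, both C9 and C10 becoming ring atoms, which is possible only because C10 is a ring CH2 lying between alkenyl C9 and carbinol C11. No stereocentre is formed: C11 keeps the epoxide configuration because its C–O bond is never broken, and the E geometry at C8=C9 should be carried over because alkenylnickel species of this kind are configurationally stable. The step needs opening at C10 (secured by the SN2 preference of iodide for the unsubstituted epoxide carbon), capture within the molecule and not between molecules (secured by syringe-pump addition and by sub-stoichiometric iodide, which keeps the iodohydrin concentration low) and no β-elimination of O11 (secured by the radical, not anionic, character of C10). Et3N·HCl keeps O11 protonated, so that no alkoxide can migrate the O13 acyl group.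

Step 18
Reactants: 29 the bis-silylated macrolactone
Product: 30 (3E,6E,9E,12S,14R)-12-hydroxy-4-(2-hydroxyethyl)-14-[(S)-2-hydroxyundecyl]-10-methyloxacyclotetradeca-3,6,9-trien-2-one
Conditions: HF·pyridine, pyridine, THF, 0 °C → rt
Reagents that add atoms: none
Why: Fluoride cleavage of both silyl ethers under buffered, weakly acidic conditions that should leave the lactone, the skipped triene and the 1,3-diol monoester untouched.

Step 19
Reactants: 30 the triol
Product: 32 2-[(3E,6E,9E,12S,14R)-12-hydroxy-14-[(S)-2-hydroxyundecyl]-10-methyl-2-oxooxacyclotetradeca-3,6,9-trien-4-yl]acetic acid (CNP0213378.2), via aldehyde 31 (not isolated)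
Conditions: TEMPO (0.3 equiv), PhI(OAc)2 (2.5 equiv), MeCN/pH 7 phosphate buffer (1:1), 0 °C → rt
Reagents that add atoms: water, O
Why: Oxoammonium (TEMPO) oxidation with PhI(OAc)2 in aqueous acetonitrile is selective for the primary alcohol and carries it through the aldehyde hydrate to the acid, the two secondary carbinols reacting far more slowly.

**Compound list**
1 | decanal | CCCCCCCCCC=O | starting material
2 | (S)-tridec-1-en-4-yl bis[(1S,2R,3S,5S)-isopinocampheyl]borinate (forms in the flask) | CCCCCCCCC[C@H](OB([C@H]1C[C@H]2C[C@@H]([C@@H]1C)C2(C)C)[C@H]1C[C@H]2C[C@@H]([C@@H]1C)C2(C)C)CC=C | intermediate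
3 | (S)-tridec-1-en-4-ol | CCCCCCCCC[C@H](O)CC=C | intermediate
4 | (S)-tert-butyldimethyl(tridec-1-en-4-yloxy)silane | CCCCCCCCC[C@H](O[Si](C)(C)C(C)(C)C)CC=C | intermediate
5 | 3-[(S)-2-(tert-butyldimethylsilyloxy)undecyl]-1,2,4-trioxolane (ozonide, forms in the flask) | CCCCCCCCC[C@H](O[Si](C)(C)C(C)(C)C)CC1OCOO1 | intermediate
6 | (S)-3-(tert-butyldimethylsilyloxy)dodecanal | CCCCCCCCC[C@H](O[Si](C)(C)C(C)(C)C)CC=O | intermediate
7 | (4S,6S)-6-(tert-butyldimethylsilyloxy)pentadec-1-en-4-yl bis[(1R,2S,3R,5R)-isopinocampheyl]borinate (forms in the flask) | CCCCCCCCC[C@H](O[Si](C)(C)C(C)(C)C)C[C@@H](OB([C@@H]1C[C@@H]2C[C@H]([C@H]1C)C2(C)C)[C@@H]1C[C@@H]2C[C@H]([C@H]1C)C2(C)C)CC=C | intermediate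
8 | (4S,6S)-6-(tert-butyldimethylsilyloxy)pentadec-1-en-4-ol (4,6-anti) | CCCCCCCCC[C@H](O[Si](C)(C)C(C)(C)C)C[C@@H](O)CC=C | intermediate
9 | tert-butyl (4S,6S)-6-(tert-butyldimethylsilyloxy)pentadec-1-en-4-yl carbonate | CCCCCCCCC[C@H](O[Si](C)(C)C(C)(C)C)C[C@@H](OC(=O)OC(C)(C)C)CC=C | intermediate
10 | (4R,6S)-4-(iodomethyl)-6-[(S)-2-(tert-butyldimethylsilyloxy)undecyl]-1,3-dioxan-2-one (4,6-cis) | CCCCCCCCC[C@H](O[Si](C)(C)C(C)(C)C)C[C@@H]1C[C@H](CI)OC(=O)O1 | intermediate
11 | (2S,4S)-4-(tert-butyldimethylsilyloxy)-1-[(R)-oxiran-2-yl]tridecan-2-ol (C10–C24 epoxy alcohol, 11,13-syn, 13,15-anti) | CCCCCCCCC[C@H](O[Si](C)(C)C(C)(C)C)C[C@@H](O)C[C@@H]1CO1 | intermediate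
12 | but-2-yn-1-ol | CC#CCO | starting material
13 | (E)-alkenylzirconocene chloride of but-2-yn-1-ol, zirconium on C3 and the oxygen as Cp2Zr(Cl) alkoxide (forms in the flask; Cp rings drawn σ-bonded) | C/C(=C\CO[Zr](Cl)(C1C=CC=C1)C1C=CC=C1)[Zr](Cl)(C1C=CC=C1)C1C=CC=C1 | intermediate
14 | (E)-3-bromobut-2-en-1-ol | OC/C=C(C)/Br | intermediate
15 | (E)-1,3-dibromobut-2-ene | BrC/C=C(C)/Br | intermediate
16 | (E)-3-(tributylstannyl)prop-2-en-1-ol | OC/C=C/[Sn](CCCC)(CCCC)CCCC | starting material
17 | (2E,5E)-6-bromohepta-2,5-dien-1-ol | OC/C=C/C/C=C(C)/Br | intermediate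
18 | (2E,5E)-1,6-dibromohepta-2,5-diene (C4–C9 unit) | BrC/C=C/C/C=C(C)/Br | intermediate
19 | tert-butyl(but-3-yn-1-yloxy)dimethylsilane | C#CCCO[Si](C)(C)C(C)(C)C | starting material
20 | [4-(tert-butyldimethylsilyloxy)but-1-yn-1-yl]lithium (forms in the flask) | [Li]C#CCCO[Si](C)(C)C(C)(C)C | intermediate
21 | methyl 5-(tert-butyldimethylsilyloxy)pent-2-ynoate | COC(=O)C#CCCO[Si](C)(C)C(C)(C)C | intermediate
22 | lithium (phenylthio)cuprate of the enoate with copper on C2 and tin on C3 cis to the ester (forms in the flask) | [Li+].COC(=O)/C([Cu-]Sc1ccccc1)=C(\[Sn](C)(C)C)CCO[Si](C)(C)C(C)(C)C | intermediate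
23 | methyl (Z)-5-(tert-butyldimethylsilyloxy)-3-(trimethylstannyl)pent-2-enoate | COC(=O)/C=C(\[Sn](C)(C)C)CCO[Si](C)(C)C(C)(C)C | intermediate
24 | (Z)-5-(tert-butyldimethylsilyloxy)-3-(trimethylstannyl)pent-2-enoic acid | OC(=O)/C=C(\[Sn](C)(C)C)CCO[Si](C)(C)C(C)(C)C | intermediate
25 | O-acylisourea of acid 24 and dicyclohexylcarbodiimide (forms in the flask) | C1CCCCC1NC(=NC1CCCCC1)OC(=O)/C=C(\[Sn](C)(C)C)CCO[Si](C)(C)C(C)(C)C | intermediate
26 | (2S,4S)-4-(tert-butyldimethylsilyloxy)-1-[(R)-oxiran-2-yl]tridecan-2-yl (Z)-5-(tert-butyldimethylsilyloxy)-3-(trimethylstannyl)pent-2-enoate | CCCCCCCCC[C@H](O[Si](C)(C)C(C)(C)C)C[C@@H](OC(=O)/C=C(\[Sn](C)(C)C)CCO[Si](C)(C)C(C)(C)C)C[C@@H]1CO1 | intermediate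
27 | (2S,4S)-4-(tert-butyldimethylsilyloxy)-1-[(R)-oxiran-2-yl]tridecan-2-yl (2E,5E,8E)-9-bromo-3-[2-(tert-butyldimethylsilyloxy)ethyl]deca-2,5,8-trienoate (precursor of the key step) | CCCCCCCCC[C@H](O[Si](C)(C)C(C)(C)C)C[C@@H](OC(=O)/C=C(CCO[Si](C)(C)C(C)(C)C)\C/C=C/C/C=C(C)/Br)C[C@@H]1CO1 | intermediate
28 | (2R,4S,6S)-6-(tert-butyldimethylsilyloxy)-2-hydroxy-1-iodopentadecan-4-yl (2E,5E,8E)-9-bromo-3-[2-(tert-butyldimethylsilyloxy)ethyl]deca-2,5,8-trienoate (iodohydrin, forms in the flask) | CCCCCCCCC[C@H](O[Si](C)(C)C(C)(C)C)C[C@@H](OC(=O)/C=C(CCO[Si](C)(C)C(C)(C)C)\C/C=C/C/C=C(C)/Br)C[C@@H](O)CI | intermediate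
29 | (3E,6E,9E,12S,14S)-12-hydroxy-10-methyl-4-[2-(tert-butyldimethylsilyloxy)ethyl]-14-[(S)-2-(tert-butyldimethylsilyloxy)undecyl]oxacyclotetradeca-3,6,9-trien-2-one (product of the key step) | CCCCCCCCC[C@H](O[Si](C)(C)C(C)(C)C)C[C@@H]1C[C@@H](O)C/C(C)=C/C/C=C/C/C(CCO[Si](C)(C)C(C)(C)C)=C\C(=O)O1 | intermediate
30 | (3E,6E,9E,12S,14R)-12-hydroxy-4-(2-hydroxyethyl)-14-[(S)-2-hydroxyundecyl]-10-methyloxacyclotetradeca-3,6,9-trien-2-one | CCCCCCCCC[C@H](O)C[C@@H]1C[C@@H](O)C/C(C)=C/C/C=C/C/C(CCO)=C\C(=O)O1 | intermediate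
31 | 2-[(3E,6E,9E,12S,14R)-12-hydroxy-14-[(S)-2-hydroxyundecyl]-10-methyl-2-oxooxacyclotetradeca-3,6,9-trien-4-yl]acetaldehyde (forms in the flask) | CCCCCCCCC[C@H](O)C[C@@H]1C[C@@H](O)C/C(C)=C/C/C=C/C/C(CC=O)=C\C(=O)O1 | intermediate
32 | 2-[(3E,6E,9E,12S,14R)-12-hydroxy-14-[(S)-2-hydroxyundecyl]-10-methyl-2-oxooxacyclotetradeca-3,6,9-trien-4-yl]acetic acid, CNP0213378.2 (11S,13R,15S in macrolide numbering) | CCCCCCCCC[C@H](O)C[C@@H]1C[C@@H](O)C/C(C)=C/C/C=C/C/C(CC(=O)O)=C\C(=O)O1 | target

**Count**
Total steps: 19. Longest linear sequence: 12 steps (steps 1–7 and 15–19, from decanal).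

**Steps most likely to fail**

1. Step 17. The C10 radical may be reduced, or captured by a nickel centre of another molecule to give oligomers, or the alkenylnickel species may be protonated or dimerise before it meets the radical. The fallback makes the same C9–C10 bond between two molecules, where the coupling is known, and closes the ring elsewhere by a known macrocyclisation. It sets out from 26 and 17 and returns at 29. Stannyl ester 26 (epoxide, no bromide) and bromodienol 17 would be coupled under the intermolecular conditions (NiI2, 4,4'-di-tert-butyl-2,2'-bipyridine, NaI, Et3N·HCl, Zn powder, DMPU, rt), by way of the iodohydrin of 26 F1, to give the C4 allylic alcohol with free C11 hydroxyl F2. The primary allylic alcohol would then be brominated selectively (CBr4, PPh3, 2,6-lutidine, CH2Cl2, −20 °C) to the allylic bromide F3, the secondary C11 carbinol reacting much more slowly. Intramolecular Stille coupling of F3 (Pd2(dba)3, AsPh3, NMP, high dilution, 40 °C) would close the 14-membered ring at C3–C4 and give 29.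

2. Step 16. Transmetalation of the α-substituted, electron-poor stannane may be slow, the tin halide formed may open the epoxide, or the allylpalladium intermediate may lose a β-hydride towards a conjugated triene. The fallback moves the coupling to the simple methyl ester, where an excess of 18 and a CuCl promoter can be used without risk to an epoxide. It sets out from 23 and 18 and returns at 27. Stille coupling under the same palladium conditions would give the methyl bromotrienoate F4, and LiOH (THF/MeOH/H2O, 0 °C → rt, then pH 4–5) the bromotrienoic acid F5. Esterification with 11 under proton-buffered carbodiimide conditions (DCC, DMAP, DMAP·HCl, CH2Cl2, 0 °C), through the O-acylisourea F6, would give 27. The buffer is needed because C4 of this acid is doubly allylic and its activated derivatives can deconjugate.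

3. Step 19. The C11 or C15 carbinol may be oxidised, or the transient β,γ-unsaturated aldehyde may drift into conjugation before it is oxidised further. The fallback oxidises before full deprotection, in two separate stages. It sets out from 29 and returns at 32. Selective cleavage of the primary silyl ether (HF·pyridine buffered with pyridine, THF, 0 °C) would give the C11,C2'-diol with O15 still silylated F7. TEMPO/PhI(OAc)2 in dry CH2Cl2 would stop at the aldehyde F8, which would be taken without purification into a Pinnick oxidation (NaClO2, NaH2PO4, 2-methyl-2-butene, t-BuOH/H2O) to the O15-silylated acid F9. HF·pyridine then frees the C15 hydroxyl to give 32.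

**Further compounds**
F1 | step 17 | (2R,4S,6S)-6-(tert-butyldimethylsilyloxy)-2-hydroxy-1-iodopentadecan-4-yl (Z)-5-(tert-butyldimethylsilyloxy)-3-(trimethylstannyl)pent-2-enoate | CCCCCCCCC[C@H](O[Si](C)(C)C(C)(C)C)C[C@@H](OC(=O)/C=C(\[Sn](C)(C)C)CCO[Si](C)(C)C(C)(C)C)C[C@@H](O)CI
F2 | step 17 | C13 ester of acid 24 with the C4–C24 chain: C4 primary allylic alcohol, free C11 hydroxyl, O15 silylated, 5E,8E | CCCCCCCCC[C@H](O[Si](C)(C)C(C)(C)C)C[C@@H](OC(=O)/C=C(\[Sn](C)(C)C)CCO[Si](C)(C)C(C)(C)C)C[C@@H](O)C/C(C)=C/C/C=C/CO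
F3 | step 17 | the C4 allylic bromide corresponding to F2 | CCCCCCCCC[C@H](O[Si](C)(C)C(C)(C)C)C[C@@H](OC(=O)/C=C(\[Sn](C)(C)C)CCO[Si](C)(C)C(C)(C)C)C[C@@H](O)C/C(C)=C/C/C=C/CBr
F4 | step 16 | methyl (2E,5E,8E)-9-bromo-3-[2-(tert-butyldimethylsilyloxy)ethyl]deca-2,5,8-trienoate | COC(=O)/C=C(CCO[Si](C)(C)C(C)(C)C)\C/C=C/C/C=C(C)/Br
F5 | step 16 | (2E,5E,8E)-9-bromo-3-[2-(tert-butyldimethylsilyloxy)ethyl]deca-2,5,8-trienoic acid | OC(=O)/C=C(CCO[Si](C)(C)C(C)(C)C)\C/C=C/C/C=C(C)/Br
F6 | step 16 | O-acylisourea of acid F5 and dicyclohexylcarbodiimide | C1CCCCC1NC(=NC1CCCCC1)OC(=O)/C=C(CCO[Si](C)(C)C(C)(C)C)\C/C=C/C/C=C(C)/Br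
F7 | step 19 | (3E,6E,9E,12S,14S)-12-hydroxy-4-(2-hydroxyethyl)-10-methyl-14-[(S)-2-(tert-butyldimethylsilyloxy)undecyl]oxacyclotetradeca-3,6,9-trien-2-one | CCCCCCCCC[C@H](O[Si](C)(C)C(C)(C)C)C[C@@H]1C[C@@H](O)C/C(C)=C/C/C=C/C/C(CCO)=C\C(=O)O1
F8 | step 19 | the C2' aldehyde corresponding to F7 | CCCCCCCCC[C@H](O[Si](C)(C)C(C)(C)C)C[C@@H]1C[C@@H](O)C/C(C)=C/C/C=C/C/C(CC=O)=C\C(=O)O1
F9 | step 19 | the C2' carboxylic acid corresponding to F7 (O15-silylated target) | CCCCCCCCC[C@H](O[Si](C)(C)C(C)(C)C)C[C@@H]1C[C@@H](O)C/C(C)=C/C/C=C/C/C(CC(=O)O)=C\C(=O)O1
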